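**Strategy.** Everything rests on annulating ring A (C1–C5, C10; eudesmane numbering) onto a ring B that (R)-carvone supplies with C7 set. Carvone is γ-oxygenated at the future C8 and inverted to the cis benzoate. Then, in one operation, hydride adds to C9 of the C5(=O)–C10(CH3)=C9 enone, the regiodefined C10 enolate captures an α-silyl ethyl vinyl ketone (C1–C10 bond, quaternary C10), and methoxide triggers desilylation and the C4–C5 aldol condensation. This three-component reductive Robinson annulation exploits the C3-oxygen/C4-methyl/C4=C5 pattern of ring A, a masked 1,5-diketone. Acetylation, isopropenyl-to-acrylate oxidation, Luche reduction and acylation complete the target.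

Key step: step 5

Remark: (E)-3-methylpent-2-enoic acid, (1-bromovinyl)trimethylsilane and N-methoxy-N-methylpropanamide are taken as purchasable. Bicyclic compounds are named as eudesmanes (C14 = methyl on C10, C15 = methyl on C4, C11–C13 = side chain on C7, β = face of C14; the C7 side chain is β throughout), and the same numbers are used for the "future" positions of the monocyclic compounds.

**Step 1**
Reactants: 1 (R)-(−)-carvone
Product: 3 triethyl{[(5S)-2-methyl-5-(prop-1-en-2-yl)cyclohexa-1,3-dien-1-yl]oxy}silane, via potassium dienolate 2 (not isolated)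
Conditions: KOt-Bu (1.1 equiv), THF, 0 °C; Et3SiCl, −78 → 0 °C
Reagents that add atoms: chlorotriethylsilane, CC[Si](Cl)(CC)CC
Why: Reversible deprotonation should give the fully conjugated (thermodynamic) dienolate by loss of a γ-hydrogen at the future C8, and O-silylation fixes it as the linear silyl dienol ether (thermodynamic enolisation/silyl enol ether formation); C7 is untouched.

**Step 2**
Reactants: 3 linear triethylsilyl dienol ether
Product: 4 (4S,5R)-4-hydroxy-2-methyl-5-(prop-1-en-2-yl)cyclohex-2-en-1-one (trans)
Conditions: mCPBA (1.05 equiv), NaHCO3, CH2Cl2, −40 → 0 °C; then 1 M HCl, THF, 0 °C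
Reagents that add atoms: 3-chloroperoxybenzoic acid (mCPBA), OOC(=O)c1cccc(Cl)c1
Why: Vinylogous Rubottom oxidation: the peracid attacks the electron-rich diene terminus (future C8) anti to the neighbouring C7 isopropenyl group, and collapse of the silyl oxocarbenium ion gives the trans γ-hydroxy enone, so the new C8 centre is set by that anti approach.

**Step 3**
Reactants: 4 trans γ-hydroxy enone
Product: 5 (1R,6R)-3-methyl-4-oxo-6-(prop-1-en-2-yl)cyclohex-2-en-1-yl benzoate (cis)
Conditions: PPh3, DIAD, PhCO2H, THF, 0 °C → rt
Reagents that add atoms: benzoic acid, OC(=O)c1ccccc1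
Why: Mitsunobu esterification of the allylic alcohol proceeds by SN2 inversion at C8 and so gives the cis benzoate needed to steer the later attack at C10; anti-elimination towards C7 is unavailable because H7 is cis to the leaving group.

**Step 4**
Reactants: 6 (1-bromovinyl)trimethylsilane; 7 N-methoxy-N-methylpropanamide
Product: 9 2-(trimethylsilyl)pent-1-en-3-one, via silylvinyl Grignard reagent 8 (not isolated)
Conditions: Mg, THF, reflux; then 7, −78 → 0 °C; cold 1 M HCl quench
Reagents that add atoms: none
Why: Weinreb ketone synthesis: the Grignard reagent adds once to the N-methoxy-N-methylamide through a stable chelate that releases the α-silyl enone only on acidic quench.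

**Step 5**
Reactants: 5 cis benzoate enone; 9 2-(trimethylsilyl)pent-1-en-3-one
Product: 13 8β-hydroxyeudesma-4,11-dien-3-one, via lithium enolate 10 (not isolated), via silyl diketone 11 (not isolated), via hydroxy diketone 12 (not isolated)
Conditions: LiBH(s-Bu)3 (1.05 equiv), THF, −78 °C; 9, −78 → 0 °C; then NaOMe, MeOH, 65 °C; non-oxidative work-up
Reagents that add atoms: none
Why: LiBH(s-Bu)3 delivers hydride to C9 of the β-unsubstituted, α-methyl enone and so gives only the C5–C10 enolate 10, whose C10 adds to the silyl-stabilised acceptor 9 (C1–C10 bond, 11); methoxide then removes silicon and the benzoate (12) and drives the C4-to-C5 aldol condensation with dehydration, which closes ring A as the 3-keto-4-ene. The closest known reaction types are the conjugate reduction–enolate trapping of enones with trialkylborohydrides and the α-silyl vinyl ketone variant of the Robinson annulation on regiodefined enolates. Ring A closes by a 6-(enolendo)-exo-trig aldol addition. C10 is the only new stereocentre and is substrate-controlled: the cis C7 isopropenyl and C8 benzoate crowd the β face (a chair-like β attack would clash 1,3-diaxially with the C8 ester), so C1 should enter from the α face and C14 ends β. The step needs 1,4- over 1,2-hydride addition (bulky hydride, unhindered C9), an enolate that does not equilibrate (aprotic, low temperature, an acceptor whose adduct is a stabilised α-silyl enolate) and a single aldol regiochemistry (only C4 onto C5 gives a six-membered enone).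

**Step 6**
Reactants: 13 8β-hydroxyeudesma-4,11-dien-3-one
Product: 14 8β-acetoxyeudesma-4,11-dien-3-one
Conditions: Ac2O, Et3N, DMAP (cat.), CH2Cl2, rt
Reagents that add atoms: acetic anhydride, CC(=O)OC(C)=O
Why: DMAP-catalysed acetylation of the axial secondary C8 alcohol, the only hydroxyl present; it is done now so that no free C8 hydroxyl ever faces a C12 ester (lactonisation).

**Step 7**
Reactants: 14 8β-acetoxyeudesma-4,11-dien-3-one
Product: 15 8β-acetoxy-12-hydroxyeudesma-4,11(13)-dien-3-one
Conditions: SeO2 (0.5 equiv), t-BuOOH, CH2Cl2, rt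
Reagents that add atoms: selenium dioxide, O=[Se]=O; tert-butyl hydroperoxide, CC(C)(C)OO
Why: Riley-type allylic oxidation (ene reaction, then 2,3-sigmatropic shift) should be confined to the electron-rich isopropenyl alkene because the conjugated C4=C5 bond is deactivated, and the methyl group is preferred over the C7 methine, which the adjacent acetoxy group deactivates; any over-oxidised enal converges in step 8.

**Step 8**
Reactants: 15 allylic alcohol
Product: 17 8β-acetoxy-3-oxoeudesma-4,11(13)-dien-12-oic acid, via enal 16 (not isolated)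
Conditions: Dess–Martin periodinane, NaHCO3, CH2Cl2, rt; crude aldehyde, then NaClO2, NaH2PO4, 2-methylbut-2-ene, t-BuOH/H2O, rt
Reagents that add atoms: sodium chlorite, [Na+].[O-]Cl=O
Why: Dess–Martin oxidation gives the 2-substituted acrolein and Pinnick oxidation of the crude aldehyde gives the acrylic acid, with 2-methylbut-2-ene scavenging hypochlorite so that the alkenes are untouched.

**Step 9**
Reactants: 17 acrylic acid
Product: 18 methyl 8β-acetoxy-3-oxoeudesma-4,11(13)-dien-12-oate
Conditions: MeI, KHCO3, DMF, rt
Reagents that add atoms: iodomethane, CI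
Why: SN2 O-methylation of the carboxylate under bicarbonate conditions leaves the acetate and the enone alone (diazoalkanes are avoided because they add to acrylates).

**Step 10**
Reactants: 18 keto ester
Product: 19 methyl 8β-acetoxy-3β-hydroxyeudesma-4,11(13)-dien-12-oate
Conditions: NaBH4, CeCl3·7H2O, MeOH, −78 °C
Reagents that add atoms: none
Why: Luche reduction should give clean 1,2-reduction of the enone beside the acrylate and the acetate, with hydride arriving axially on the α face anti to the angular C14 methyl, so that the new C3 hydroxyl is β (equatorial).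

**Step 11**
Reactants: 19 allylic alcohol; 20 (E)-3-methylpent-2-enoic acid
Product: 21 methyl 8β-acetoxy-3β-[(2E)-3-methylpent-2-enoyloxy]eudesma-4,11(13)-dien-12-oate (target)
Conditions: EDC·HCl, DMAP, CH2Cl2, 0 °C → rt
Reagents that add atoms: none
Why: Steglich-type carbodiimide/DMAP esterification acylates the allylic secondary alcohol with retention at C3, and activation without strong base should limit E/Z scrambling or deconjugation of the β,β-disubstituted acrylate.

**Compound list**
1 | (R)-(−)-carvone, (5R)-2-methyl-5-(prop-1-en-2-yl)cyclohex-2-en-1-one | C=C(C)[C@H]1CC(=O)C(C)=CC1 | starting material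
2 | potassium (5S)-2-methyl-5-(prop-1-en-2-yl)cyclohexa-1,3-dien-1-olate | C=C(C)[C@H]1CC([O-])=C(C)C=C1.[K+] | intermediate
3 | triethyl{[(5S)-2-methyl-5-(prop-1-en-2-yl)cyclohexa-1,3-dien-1-yl]oxy}silane | C=C(C)[C@H]1CC(O[Si](CC)(CC)CC)=C(C)C=C1 | intermediate
4 | (4S,5R)-4-hydroxy-2-methyl-5-(prop-1-en-2-yl)cyclohex-2-en-1-one (OH trans to isopropenyl) | C=C(C)[C@H]1CC(=O)C(C)=C[C@@H]1O | intermediate
5 | (1R,6R)-3-methyl-4-oxo-6-(prop-1-en-2-yl)cyclohex-2-en-1-yl benzoate (ester cis to isopropenyl) | C=C(C)[C@H]1CC(=O)C(C)=C[C@H]1OC(=O)c2ccccc2 | intermediate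
6 | (1-bromovinyl)trimethylsilane | C=C(Br)[Si](C)(C)C | starting material
7 | N-methoxy-N-methylpropanamide | CCC(=O)N(C)OC | starting material
8 | [1-(trimethylsilyl)vinyl]magnesium bromide | C=C([Mg]Br)[Si](C)(C)C | intermediate
9 | 2-(trimethylsilyl)pent-1-en-3-one | CCC(=O)C(=C)[Si](C)(C)C | intermediate
10 | lithium (4R,5R)-4-(benzoyloxy)-2-methyl-5-(prop-1-en-2-yl)cyclohex-1-en-1-olate | C=C(C)[C@H]1CC([O-])=C(C)C[C@H]1OC(=O)c2ccccc2.[Li+] | intermediate
11 | (1R,2R,5S)-5-methyl-4-oxo-5-[3-oxo-2-(trimethylsilyl)pentyl]-2-(prop-1-en-2-yl)cyclohexyl benzoate (silyl-bearing carbon unassigned; present as its lithium enolate) | C=C(C)[C@H]1CC(=O)[C@](C)(CC(C(=O)CC)[Si](C)(C)C)C[C@H]1OC(=O)c2ccccc2 | intermediate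
12 | (2R,4R,5R)-4-hydroxy-2-methyl-2-(3-oxopentyl)-5-(prop-1-en-2-yl)cyclohexan-1-one | C=C(C)[C@H]1CC(=O)[C@](C)(CCC(=O)CC)C[C@H]1O | intermediate
13 | 8β-hydroxyeudesma-4,11-dien-3-one, (4aR,6R,7R)-6-hydroxy-1,4a-dimethyl-7-(prop-1-en-2-yl)-4,4a,5,6,7,8-hexahydronaphthalen-2(3H)-one | C=C(C)[C@H]1CC2=C(C)C(=O)CC[C@]2(C)C[C@H]1O | intermediate
14 | 8β-acetoxyeudesma-4,11-dien-3-one | C=C(C)[C@H]1CC2=C(C)C(=O)CC[C@]2(C)C[C@H]1OC(C)=O | intermediate
15 | 8β-acetoxy-12-hydroxyeudesma-4,11(13)-dien-3-one | C=C(CO)[C@H]1CC2=C(C)C(=O)CC[C@]2(C)C[C@H]1OC(C)=O | intermediate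
16 | 8β-acetoxy-3-oxoeudesma-4,11(13)-dien-12-al | C=C(C=O)[C@H]1CC2=C(C)C(=O)CC[C@]2(C)C[C@H]1OC(C)=O | intermediate
17 | 8β-acetoxy-3-oxoeudesma-4,11(13)-dien-12-oic acid | C=C(C(=O)O)[C@H]1CC2=C(C)C(=O)CC[C@]2(C)C[C@H]1OC(C)=O | intermediate
18 | methyl 8β-acetoxy-3-oxoeudesma-4,11(13)-dien-12-oate | C=C(C(=O)OC)[C@H]1CC2=C(C)C(=O)CC[C@]2(C)C[C@H]1OC(C)=O | intermediate
19 | methyl 8β-acetoxy-3β-hydroxyeudesma-4,11(13)-dien-12-oate | C=C(C(=O)OC)[C@H]1CC2=C(C)[C@@H](O)CC[C@]2(C)C[C@H]1OC(C)=O | intermediate
20 | (E)-3-methylpent-2-enoic acid | CC/C(C)=C/C(=O)O | starting material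
21 | methyl 2-[(2R,3R,4aR,7S)-3-acetoxy-4a,8-dimethyl-7-{[(2E)-3-methylpent-2-enoyl]oxy}-1,2,3,4,4a,5,6,7-octahydronaphthalen-2-yl]prop-2-enoate | C=C(C(=O)OC)[C@H]1CC2=C(C)[C@@H](OC(=O)/C=C(\C)CC)CC[C@]2(C)C[C@H]1OC(C)=O | target

**Count.** Total: 11 steps. Longest linear sequence: 10 steps (1, 2, 3, 5, 6, 7, 8, 9, 10, 11); step 4 is a one-step side branch.

**Steps most likely to fail**

Step 5. Hydride may add 1,2 or attack the benzoate, the lithium enolate may equilibrate or polymerise the acceptor, or the acceptor may reach C10 from the β face. Fallback (from 5, back at 13): an enolate-free, auxiliary-controlled annulation. Compound 5 is reduced with LiBH(s-Bu)3 and the enolate protonated to the saturated ketone F1 (C10 epimers, inconsequential). F1 is condensed with (R)-1-phenylethylamine to the imine F2. Its secondary enamine tautomer should add to pent-1-en-3-one under neutral conditions on the face dictated by the auxiliary, giving the imine adduct F3. Aqueous acetic acid releases the 1,5-diketone F4 and the amine, and NaOMe/MeOH cyclises and debenzoylates F4 to 13.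

Step 1. Deprotonation at the α′ carbon (C6) instead of the γ carbon would give the cross-conjugated dienol ether, and base-induced double-bond migration could aromatise the ring. Fallback (from 1, back at 4): thermodynamic enol acetylation under acid instead of base. Isopropenyl acetate with catalytic TsOH should convert 1 through reversible acid-catalysed enolisation into the linear dienyl acetate F5. Buffered mCPBA in wet CH2Cl2 then oxidises F5 at the γ carbon anti to the isopropenyl group, and hydrolytic loss of the acetyl group returns 4.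

Step 7. Ene attack at the C7 methine, allylic rearrangement or stalling at low conversion would erode the oxidation. Fallback (from 14, back at 16): ene-type chlorination with Ca(OCl)2/CO2 in CH2Cl2–H2O should give the allylic chloride F6 with the double bond kept as the C11=C13 methylene. Trimethylamine N-oxide in DMSO then displaces chloride and fragments to the enal 16, which enters the chlorite oxidation of step 8.

**Further compounds**
F1 | step 5 | (1R,2R)-5-methyl-4-oxo-2-(prop-1-en-2-yl)cyclohexyl benzoate (C5 epimers) | C=C(C)[C@H]1CC(=O)C(C)C[C@H]1OC(=O)c2ccccc2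
F2 | step 5 | N-[(1R)-1-phenylethyl] imine of F1 | C=C(C)[C@H]1CC(=N[C@H](C)c2ccccc2)C(C)C[C@H]1OC(=O)c3ccccc3
F3 | step 5 | N-[(1R)-1-phenylethyl] imine of the C10-quaternary Michael adduct | C=C(C)[C@H]1CC(=N[C@H](C)c2ccccc2)[C@](C)(CCC(=O)CC)C[C@H]1OC(=O)c3ccccc3
F4 | step 5 | (1R,2R,5R)-5-methyl-4-oxo-5-(3-oxopentyl)-2-(prop-1-en-2-yl)cyclohexyl benzoate | C=C(C)[C@H]1CC(=O)[C@](C)(CCC(=O)CC)C[C@H]1OC(=O)c2ccccc2
F5 | step 1 | (5S)-2-methyl-5-(prop-1-en-2-yl)cyclohexa-1,3-dien-1-yl acetate | C=C(C)[C@H]1CC(OC(C)=O)=C(C)C=C1
F6 | step 7 | 8β-acetoxy-12-chloroeudesma-4,11(13)-dien-3-one | C=C(CCl)[C@H]1CC2=C(C)C(=O)CC[C@]2(C)C[C@H]1OC(C)=O
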